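The rate constants are assumed; the result is computed.

I cannot get the whole weighed charge of free catalyst to work in this flask, since step one spends part of it on the impurity.

left-handed substrate 1.0 mM; partner 1.50 mM; free catalyst 5.0 µM; impurity 0.67 µM; right-handed substrate 1.0 mM

    free catalyst + impurity → spent catalyst (k1 = 1.25 × 10⁷ L mol⁻¹ s⁻¹)
    partner + free catalyst + right-handed substrate → free catalyst + right-handed product (k2 = 1.17 × 10⁶ L² mol⁻² s⁻¹)
    partner + free catalyst + left-handed substrate → free catalyst + left-handed product (k3 = 2.46 × 10⁶ L² mol⁻² s⁻¹)

1. apparent order in free catalyst when 50% of the left-handed substrate and right-handed substrate together are converted (percent change of the rate of making left-handed product for one percent more free catalyst charged)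
2. apparent order in partner when 50% of the left-handed substrate and right-handed substrate together are converted (percent change of the rate of making left-handed product for one percent more partner charged)

- free catalyst is single-handed; left-handed substrate and right-handed substrate are mirror images of each other, charged as a racemate, each of them at the stated concentration
- charge of left-handed substrate (flask): 1.0 mM

- At the charged amounts, the impurity lasts 0.0160 s against the free catalyst, while left-handed substrate lasts 62.6 s; because the first time is far shorter than the second, I subtract 0.67 µM from [free catalyst] at the start.
- The leverage of a charge, 1.15 for free catalyst here, is that charge over what stands of it after a withdrawal that does not grow with it.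
- In this flask, both substrate steps are first order in [partner] and [free catalyst], so more of either speeds the clock without moving the split at 50% conversion, and I expect order 1.15 in free catalyst.
- Partner, the limiting reagent, will stand at 0.500 mM when you reach that conversion, so I expect order 3.00 in partner.

- The forecast gives the same, 1.155 and 3, saying that “at fixed conversion the catalyst only rescales time”.
- The simulation gives 1.2 and 3.0.
- In this flask, impurity stands at 0% by 8.00 s and free catalyst at 86.6%, the inverse of the leverage, and it still stands at 86.6% at 800 s, while both substrate steps draw partner down to 41.6% at 80.0 s and reach 50% conversion at 109 s. In the flask with twice the free catalyst, leverage falls to 1.07, working catalyst rises to 9.33 µM, and the time to that conversion carries the factor 0.464.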